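**Retrosynthetic overview**
1. Rings are lettered A (2,4,6-trihydroxyphenoxy end) to H (3,4,5-trihydroxyphenoxy end). All 21 hydroxyls travel as methyl ethers and are freed last with BBr3, after a copper-mediated E–O–F union of an A–E aryl bromide with an F–G–H phenol.
2. The route rests on ring G: C1 carries the oxygen to ring F, C2 is its only C–H, C3, C4 and C5 carry hydroxyls and C6 carries the oxygen to ring H. C3–C6 with their four oxygens are the four carbons of dimethyl squarate; C1–C2 come from a two-carbon aryloxyvinyl unit hung on the ring F oxygen.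
3. Ring G is the only ring made de novo: ring F phenol → dichlorovinyl ether → lithium aryloxyacetylide → squarate adduct, O-methylation, cis-semihydrogenation, then thermal cyclobutenone-to-phenol ring expansion. Its single free hydroxyl (C6) is then arylated with ring H.
4. Rings A–E are bought as benzenes and joined one by one: a phenol is arylated with a halobenzaldehyde (copper catalysis for B, C, D; fluoride displacement for the crowded D–O–E ether), and Dakin oxidation of the aldehyde gives the next phenol.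
5. Order of ring formation: ring G alone (step 6); all other rings are preformed.

Key step: step 6

Assumption: the target is achiral, so the one stereocentre on the way (C4 of the cyclobutenones, then the sp3 carbon of the dienone) is carried racemic and is erased on aromatisation; 4-bromo-2,6-dimethoxybenzaldehyde, 2,4,6-trimethoxyphenol and 1-bromo-2-fluoro-4,5-dimethoxybenzene are taken as catalogue compounds.

**Fragment F–G–H**

Step 1
Reactants: 1 3-hydroxy-4,5-dimethoxybenzaldehyde
Product: 2 3-{[(E)-1,2-dichloroethenyl]oxy}-4,5-dimethoxybenzaldehyde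
Conditions: Cl2C=CHCl, K2CO3, DMF, 70 °C
Reagents that add atoms: trichloroethylene, ClC=C(Cl)Cl
Why: Base-induced elimination of trichloroethylene to dichloroacetylene and anti addition of the phenoxide (dichlorovinyl ether synthesis) should give the E ether, which serves both as protection of the future O–G oxygen and as the alkyne precursor, while the non-enolisable aldehyde is untouched.

Step 2
Reactants: 2 3-{[(E)-1,2-dichloroethenyl]oxy}-4,5-dimethoxybenzaldehyde
Product: 4 3-{[(E)-1,2-dichloroethenyl]oxy}-4,5-dimethoxyphenol, via aryl formate 3 (not isolated)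
Conditions: mCPBA, CH2Cl2, 0 °C to rt; then K2CO3, MeOH, rt
Reagents that add atoms: mCPBA, OOC(=O)c1cccc(Cl)c1
Why: Dakin-type Baeyer–Villiger oxidation in which the aryl group para to a methoxy group migrates; the doubly chlorinated, electron-poor enol ether should not be epoxidised at a competing rate, and methanolysis of the formate frees the phenol.

Step 3
Reactants: 4 3-{[(E)-1,2-dichloroethenyl]oxy}-4,5-dimethoxyphenol
Product: 5 5-(benzyloxy)-1-{[(E)-1,2-dichloroethenyl]oxy}-2,3-dimethoxybenzene
Conditions: BnBr, K2CO3, DMF, rt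
Reagents that add atoms: benzyl bromide, BrCc1ccccc1
Why: Williamson etherification of an unhindered phenoxide; the benzyl group marks the oxygen that will later be joined to ring E.

Step 4
Reactants: 5 5-(benzyloxy)-1-{[(E)-1,2-dichloroethenyl]oxy}-2,3-dimethoxybenzene; 6 dimethyl squarate
Product: 9 rac-4-{[5-(benzyloxy)-2,3-dimethoxyphenoxy]ethynyl}-2,3,4-trimethoxycyclobut-2-en-1-one, via lithium aryloxyacetylide 7 (not isolated), via lithium cyclobutenolate 8 (not isolated)
Conditions: n-BuLi (2.1 equiv), THF, −78 to −40 °C; cannulated into 6, THF, −78 °C; MeOTf, −78 to 0 °C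
Reagents that add atoms: methyl triflate, COS(=O)(=O)C(F)(F)F
Why: Deprotonation, loss of chloride and chlorine–lithium exchange turn the dichlorovinyl ether into the lithium acetylide, which adds 1,2 to one carbonyl of the squarate ester (known acetylide addition to squarates), and the tertiary lithium alkoxide is O-methylated in the flask; the new quaternary centre is racemic and becomes sp2 in step 6.

Step 5
Reactants: 9 rac-4-{[5-(benzyloxy)-2,3-dimethoxyphenoxy]ethynyl}-2,3,4-trimethoxycyclobut-2-en-1-one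
Product: 10 rac-4-{(Z)-2-[5-(benzyloxy)-2,3-dimethoxyphenoxy]ethenyl}-2,3,4-trimethoxycyclobut-2-en-1-one
Conditions: H2 (1 atm), Pd/CaCO3 poisoned with Pb(OAc)2, quinoline, EtOAc, rt
Reagents that add atoms: none
Why: Syn delivery of hydrogen on the poisoned palladium surface (Lindlar reduction of an ynol ether) should give the Z enol ether, while the benzyl ether and the tetrasubstituted dimethoxy-enone double bond are inert to this catalyst.

Step 6
Reactants: 10 rac-4-{(Z)-2-[5-(benzyloxy)-2,3-dimethoxyphenoxy]ethenyl}-2,3,4-trimethoxycyclobut-2-en-1-one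
Product: 13 6-[5-(benzyloxy)-2,3-dimethoxyphenoxy]-2,3,4-trimethoxyphenol, via dienylketene 11 (not isolated), via cyclohexadienone 12 (not isolated)
Conditions: degassed toluene (0.01 M), 110 °C
Reagents that add atoms: none
Why: Heating opens the cyclobutenone by conrotatory four-electron electrocyclic cleavage of the C1–C4 bond to the (3Z,5Z)-dienylketene 11, whose ketene carbon and aryloxy-bearing vinyl carbon join in a disrotatory six-electron electrocyclisation to cyclohexa-2,4-dienone 12, and enolisation of its C–H gives phenol 13. The closest known reaction type is the Moore rearrangement of squarate-derived 4-alkenyl-4-alkoxycyclobutenones to hydroquinone monoethers. Ring G is closed in this six-electron electrocyclic mode with formation of one C–C bond (future C6–C1); the ketene carbon and the three other squarate carbons become C6, C5, C4 and C3, the vinyl carbons become C2 and C1. No stereocentre survives, because the racemic quaternary carbon of 10 becomes sp2 on ring opening and the sp3 carbon of 12 is erased by tautomerisation. The step needs torquoselectivity, which the 4-methoxy donor secures by rotating outward and so turning the vinyl group inward, cis to the ketene; the ketene carbon carries no substituent that could clash with the inward-pointing Z aryloxy group, so closure should outrun intermolecular ketene trapping in dilute aprotic solution. The position of the phenol is fixed by connectivity, since only the ketene oxygen ends as a free hydroxyl, at the carbon flanked by the ring F ether and a methoxy group, which is where ring H has to go.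

Step 7
Reactants: 13 6-[5-(benzyloxy)-2,3-dimethoxyphenoxy]-2,3,4-trimethoxyphenol; 14 5-bromo-1,2,3-trimethoxybenzene
Product: 15 5-(benzyloxy)-1,2-dimethoxy-3-[3,4,5-trimethoxy-2-(3,4,5-trimethoxyphenoxy)phenoxy]benzene (F–G–H benzyl ether)
Conditions: CuI (cat.), picolinic acid, K3PO4, DMSO, 90 °C, argon
Reagents that add atoms: none
Why: Ullmann-type copper-catalysed diaryl ether synthesis with a picolinate ligand, a combination suited to a di-ortho-substituted phenol and an aryl bromide with two free ortho positions; the benzyl ether is inert.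

Step 8
Reactants: 15 F–G–H benzyl ether
Product: 16 3,4-dimethoxy-5-[3,4,5-trimethoxy-2-(3,4,5-trimethoxyphenoxy)phenoxy]phenol (F–G–H phenol)
Conditions: H2 (1 atm), Pd/C, EtOAc–MeOH, rt
Reagents that add atoms: none
Why: Hydrogenolysis of the benzylic C–O bond frees the ring F hydroxyl; methyl and diaryl ethers are stable.

**Fragment A–E**

Step 9
Reactants: 17 2,4,6-trimethoxyphenol; 18 4-bromo-2,6-dimethoxybenzaldehyde
Product: 19 2,6-dimethoxy-4-(2,4,6-trimethoxyphenoxy)benzaldehyde (A–B aldehyde)
Conditions: CuI (cat.), picolinic acid, K3PO4, DMSO, 90 °C, argon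
Reagents that add atoms: none
Why: Ullmann-type coupling of a hindered, electron-rich phenol with an unhindered aryl bromide that is activated by its para formyl group.

Step 10
Reactants: 19 A–B aldehyde
Product: 21 2,6-dimethoxy-4-(2,4,6-trimethoxyphenoxy)phenol (A–B phenol), via aryl formate 20 (not isolated)
Conditions: mCPBA (1.1 equiv), CH2Cl2, 0 °C; then K2CO3, MeOH, rt
Reagents that add atoms: mCPBA, OOC(=O)c1cccc(Cl)c1
Why: Dakin-type Baeyer–Villiger oxidation, fast for a 2,6-dialkoxybenzaldehyde with a para aryloxy group, followed by formate methanolysis.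

Step 11
Reactants: 14 5-bromo-1,2,3-trimethoxybenzene
Product: 23 6-bromo-2,3,4-trimethoxybenzaldehyde, via chloro(methoxy)methyl arene 22 (not isolated)
Conditions: Cl2CHOMe, TiCl4, CH2Cl2, 0 °C; then H2O
Reagents that add atoms: dichloromethyl methyl ether, COC(Cl)Cl; water, O
Why: Rieche formylation; the two free positions of the symmetrical arene are equivalent and each is ortho and para to a methoxy group, so a single aldehyde should form.

Step 12
Reactants: 21 A–B phenol; 23 6-bromo-2,3,4-trimethoxybenzaldehyde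
Product: 24 6-[2,6-dimethoxy-4-(2,4,6-trimethoxyphenoxy)phenoxy]-2,3,4-trimethoxybenzaldehyde (A–B–C aldehyde)
Conditions: CuI (cat.), picolinic acid, K3PO4, DMSO, 100 °C, argon
Reagents that add atoms: none
Why: Ullmann-type coupling in which the ortho formyl group activates the bromide and can chelate copper, which should offset the tri-ortho substitution of the new ether.

Step 13
Reactants: 24 A–B–C aldehyde
Product: 26 6-[2,6-dimethoxy-4-(2,4,6-trimethoxyphenoxy)phenoxy]-2,3,4-trimethoxyphenol (A–B–C phenol), via aryl formate 25 (not isolated)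
Conditions: mCPBA (1.1 equiv), CH2Cl2, 0 °C; then K2CO3, MeOH, rt
Reagents that add atoms: mCPBA, OOC(=O)c1cccc(Cl)c1
Why: Dakin-type Baeyer–Villiger oxidation of an aldehyde with two ortho and one para oxygen substituent, then methanolysis.

Step 14
Reactants: 26 A–B–C phenol; 18 4-bromo-2,6-dimethoxybenzaldehyde
Product: 27 2,6-dimethoxy-4-{2,3,4-trimethoxy-6-[2,6-dimethoxy-4-(2,4,6-trimethoxyphenoxy)phenoxy]phenoxy}benzaldehyde (A–B–C–D aldehyde)
Conditions: CuI (cat.), picolinic acid, K3PO4, DMSO, 90 °C, argon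
Reagents that add atoms: none
Why: Ullmann-type coupling, again pairing a hindered phenol with the unhindered, formyl-activated bromide.

Step 15
Reactants: 27 A–B–C–D aldehyde
Product: 29 2,6-dimethoxy-4-{2,3,4-trimethoxy-6-[2,6-dimethoxy-4-(2,4,6-trimethoxyphenoxy)phenoxy]phenoxy}phenol (A–B–C–D phenol), via aryl formate 28 (not isolated)
Conditions: mCPBA (1.1 equiv), CH2Cl2, 0 °C; then K2CO3, MeOH, rt
Reagents that add atoms: mCPBA, OOC(=O)c1cccc(Cl)c1
Why: Dakin-type Baeyer–Villiger oxidation as in step 10.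

Step 16
Reactants: 30 1-bromo-2-fluoro-4,5-dimethoxybenzene
Product: 33 3-bromo-2-fluoro-5,6-dimethoxybenzaldehyde, via aryllithium 31 (not isolated), via lithium hemiaminalate 32 (not isolated)
Conditions: LiN(i-Pr)2, THF, −78 °C; DMF, −78 °C; then aq. HCl
Reagents that add atoms: N,N-dimethylformamide, CN(C)C=O
Why: Directed ortho-lithiation at the hydrogen flanked by fluorine and methoxy (the most acidic site), kept at −78 °C to avoid aryne formation, then formylation with DMF.

Step 17
Reactants: 29 A–B–C–D phenol; 33 3-bromo-2-fluoro-5,6-dimethoxybenzaldehyde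
Product: 34 3-bromo-5,6-dimethoxy-2-(A–B–C–D aryloxy)benzaldehyde (A–E bromo aldehyde; the aryloxy group is that of phenol 29)
Conditions: Cs2CO3, DMSO, 100 °C, argon
Reagents that add atoms: none
Why: Nucleophilic aromatic substitution of fluoride through a Meisenheimer adduct stabilised by the ortho formyl group, the reaction type of choice for a tetra-ortho-substituted diaryl ether; the bromide, meta to the formyl group, is not activated.

Step 18
Reactants: 34 A–E bromo aldehyde
Product: 36 3-bromo-5,6-dimethoxy-2-(A–B–C–D aryloxy)phenol (A–E bromo phenol), via aryl formate 35 (not isolated)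
Conditions: mCPBA (1.2 equiv), CH2Cl2, 0 °C to rt; then K2CO3, MeOH, rt
Reagents that add atoms: mCPBA, OOC(=O)c1cccc(Cl)c1
Why: Dakin-type Baeyer–Villiger oxidation, with aryl migration favoured by the ortho aryloxy and ortho methoxy groups.

Step 19
Reactants: 36 A–E bromo phenol
Product: 37 1-bromo-3,4,5-trimethoxy-2-(A–B–C–D aryloxy)benzene (A–E bromide)
Conditions: MeI, K2CO3, DMF, 40 °C
Reagents that add atoms: iodomethane, CI
Why: Williamson O-methylation completes the methoxy pattern of ring E and leaves the bromide as the handle for the union.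

**Union and deprotection**

Step 20
Reactants: 37 A–E bromide; 16 F–G–H phenol
Product: 38 henicosa-O-methyl ether of the target (permethylated octamer A–H)
Conditions: CuI, N,N-dimethylglycine·HCl, Cs2CO3, dioxane, 105 °C, argon
Reagents that add atoms: none
Why: Ullmann-type diaryl ether coupling with an amino acid ligand, here between an unhindered phenol (ring F oxygen between two C–H) and an aryl bromide with only one ortho substituent.

Step 21
Reactants: 38 permethylated octamer
Product: 39 CNP0309601.0 (target)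
Conditions: BBr3 (excess, at least 3 equiv per OMe), CH2Cl2, −78 °C to rt, argon; then MeOH, H2O, 0 °C
Reagents that add atoms: none
Why: Lewis acid ether cleavage in which bromide attacks the methyl carbon of each boron-complexed aryl methyl ether; the seven diaryl ether bonds have no sp3 carbon and should survive.

**Compound list**
1 | 3-hydroxy-4,5-dimethoxybenzaldehyde | COc1cc(C=O)cc(O)c1OC | starting material
2 | 3-{[(E)-1,2-dichloroethenyl]oxy}-4,5-dimethoxybenzaldehyde | COc1cc(C=O)cc(O/C(Cl)=C\Cl)c1OC | intermediate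
3 | 3-{[(E)-1,2-dichloroethenyl]oxy}-4,5-dimethoxyphenyl formate (not isolated) | COc1cc(OC=O)cc(O/C(Cl)=C\Cl)c1OC | intermediate
4 | 3-{[(E)-1,2-dichloroethenyl]oxy}-4,5-dimethoxyphenol | COc1cc(O)cc(O/C(Cl)=C\Cl)c1OC | intermediate
5 | 5-(benzyloxy)-1-{[(E)-1,2-dichloroethenyl]oxy}-2,3-dimethoxybenzene | COc1cc(OCc2ccccc2)cc(O/C(Cl)=C\Cl)c1OC | intermediate
6 | dimethyl squarate | COC1=C(OC)C(=O)C1=O | starting material
7 | lithium [5-(benzyloxy)-2,3-dimethoxyphenoxy]acetylide (not isolated) | [Li]C#COc1cc(OCc2ccccc2)cc(OC)c1OC | intermediate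
8 | lithium alkoxide of the squarate adduct, racemic (not isolated) | [Li]OC1(C#COc2cc(OCc3ccccc3)cc(OC)c2OC)C(OC)=C(OC)C1=O | intermediate
9 | rac-4-{[5-(benzyloxy)-2,3-dimethoxyphenoxy]ethynyl}-2,3,4-trimethoxycyclobut-2-en-1-one | COC1=C(OC)C(OC)(C#COc2cc(OCc3ccccc3)cc(OC)c2OC)C1=O | intermediate
10 | rac-4-{(Z)-2-[5-(benzyloxy)-2,3-dimethoxyphenoxy]ethenyl}-2,3,4-trimethoxycyclobut-2-en-1-one | COC1=C(OC)C(OC)(/C=C\Oc2cc(OCc3ccccc3)cc(OC)c2OC)C1=O | intermediate
11 | (3Z,5Z)-6-[5-(benzyloxy)-2,3-dimethoxyphenoxy]-2,3,4-trimethoxyhexa-1,3,5-trien-1-one (dienylketene, not isolated) | O=C=C(OC)/C(OC)=C(OC)\C=C/Oc1cc(OCc2ccccc2)cc(OC)c1OC | intermediate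
12 | rac-6-[5-(benzyloxy)-2,3-dimethoxyphenoxy]-2,3,4-trimethoxycyclohexa-2,4-dien-1-one (not isolated) | COC1=CC(Oc2cc(OCc3ccccc3)cc(OC)c2OC)C(=O)C(OC)=C1OC | intermediate
13 | 6-[5-(benzyloxy)-2,3-dimethoxyphenoxy]-2,3,4-trimethoxyphenol | Oc1c(OC)c(OC)c(OC)cc1Oc1cc(OCc2ccccc2)cc(OC)c1OC | intermediate
14 | 5-bromo-1,2,3-trimethoxybenzene | COc1cc(Br)cc(OC)c1OC | starting material
15 | F–G–H benzyl ether | COc1cc(Oc2c(OC)c(OC)c(OC)cc2Oc2cc(OCc3ccccc3)cc(OC)c2OC)cc(OC)c1OC | intermediate
16 | F–G–H phenol | COc1cc(Oc2c(OC)c(OC)c(OC)cc2Oc2cc(O)cc(OC)c2OC)cc(OC)c1OC | intermediate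
17 | 2,4,6-trimethoxyphenol | COc1cc(OC)c(O)c(OC)c1 | starting material
18 | 4-bromo-2,6-dimethoxybenzaldehyde | COc1cc(Br)cc(OC)c1C=O | starting material
19 | A–B aldehyde | COc1cc(OC)c(Oc2cc(OC)c(C=O)c(OC)c2)c(OC)c1 | intermediate
20 | A–B aryl formate (not isolated) | COc1cc(OC)c(Oc2cc(OC)c(OC=O)c(OC)c2)c(OC)c1 | intermediate
21 | A–B phenol | COc1cc(OC)c(Oc2cc(OC)c(O)c(OC)c2)c(OC)c1 | intermediate
22 | rac-1-bromo-2-[chloro(methoxy)methyl]-3,4,5-trimethoxybenzene (not isolated) | COC(Cl)c1c(Br)cc(OC)c(OC)c1OC | intermediate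
23 | 6-bromo-2,3,4-trimethoxybenzaldehyde | COc1cc(Br)c(C=O)c(OC)c1OC | intermediate
24 | A–B–C aldehyde | COc1cc(OC)c(Oc2cc(OC)c(Oc3cc(OC)c(OC)c(OC)c3C=O)c(OC)c2)c(OC)c1 | intermediate
25 | A–B–C aryl formate (not isolated) | COc1cc(OC)c(Oc2cc(OC)c(Oc3cc(OC)c(OC)c(OC)c3OC=O)c(OC)c2)c(OC)c1 | intermediate
26 | A–B–C phenol | COc1cc(OC)c(Oc2cc(OC)c(Oc3cc(OC)c(OC)c(OC)c3O)c(OC)c2)c(OC)c1 | intermediate
27 | A–B–C–D aldehyde | COc1cc(OC)c(Oc2cc(OC)c(Oc3cc(OC)c(OC)c(OC)c3Oc3cc(OC)c(C=O)c(OC)c3)c(OC)c2)c(OC)c1 | intermediate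
28 | A–B–C–D aryl formate (not isolated) | COc1cc(OC)c(Oc2cc(OC)c(Oc3cc(OC)c(OC)c(OC)c3Oc3cc(OC)c(OC=O)c(OC)c3)c(OC)c2)c(OC)c1 | intermediate
29 | A–B–C–D phenol | COc1cc(OC)c(Oc2cc(OC)c(Oc3cc(OC)c(OC)c(OC)c3Oc3cc(OC)c(O)c(OC)c3)c(OC)c2)c(OC)c1 | intermediate
30 | 1-bromo-2-fluoro-4,5-dimethoxybenzene | COc1cc(F)c(Br)cc1OC | starting material
31 | (3-bromo-2-fluoro-5,6-dimethoxyphenyl)lithium (not isolated) | [Li]c1c(F)c(Br)cc(OC)c1OC | intermediate
32 | lithium (3-bromo-2-fluoro-5,6-dimethoxyphenyl)(dimethylamino)methanolate, racemic (not isolated) | [Li]OC(N(C)C)c1c(F)c(Br)cc(OC)c1OC | intermediate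
33 | 3-bromo-2-fluoro-5,6-dimethoxybenzaldehyde | COc1cc(Br)c(F)c(C=O)c1OC | intermediate
34 | A–E bromo aldehyde | COc1cc(OC)c(Oc2cc(OC)c(Oc3cc(OC)c(OC)c(OC)c3Oc3cc(OC)c(Oc4c(Br)cc(OC)c(OC)c4C=O)c(OC)c3)c(OC)c2)c(OC)c1 | intermediate
35 | A–E bromo aryl formate (not isolated) | COc1cc(OC)c(Oc2cc(OC)c(Oc3cc(OC)c(OC)c(OC)c3Oc3cc(OC)c(Oc4c(Br)cc(OC)c(OC)c4OC=O)c(OC)c3)c(OC)c2)c(OC)c1 | intermediate
36 | A–E bromo phenol | COc1cc(OC)c(Oc2cc(OC)c(Oc3cc(OC)c(OC)c(OC)c3Oc3cc(OC)c(Oc4c(Br)cc(OC)c(OC)c4O)c(OC)c3)c(OC)c2)c(OC)c1 | intermediate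
37 | A–E bromide | COc1cc(OC)c(Oc2cc(OC)c(Oc3cc(OC)c(OC)c(OC)c3Oc3cc(OC)c(Oc4c(Br)cc(OC)c(OC)c4OC)c(OC)c3)c(OC)c2)c(OC)c1 | intermediate
38 | permethylated octamer A–H (21 OMe) | COc1cc(OC)c(Oc2cc(OC)c(Oc3cc(OC)c(OC)c(OC)c3Oc3cc(OC)c(Oc4c(Oc5cc(OC)c(OC)c(Oc6cc(OC)c(OC)c(OC)c6Oc6cc(OC)c(OC)c(OC)c6)c5)cc(OC)c(OC)c4OC)c(OC)c3)c(OC)c2)c(OC)c1 | intermediate
39 | CNP0309601.0 | Oc1cc(O)c(Oc2cc(O)c(Oc3cc(O)c(O)c(O)c3Oc3cc(O)c(Oc4c(Oc5cc(O)c(O)c(Oc6cc(O)c(O)c(O)c6Oc6cc(O)c(O)c(O)c6)c5)cc(O)c(O)c4O)c(O)c3)c(O)c2)c(O)c1 | target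

**Step count**
Total: 21 steps. Longest linear sequence: 11 steps (9, 10, 12, 13, 14, 15, 17, 18, 19, 20, 21, from 17 and 18).

**Three steps most likely to fail**

Step 6 (thermal ring expansion). The ring opening may turn the vinyl group outward, so that the ketene cannot close and is lost to dimerisation or trapping. The closure may also be slowed by the inward-pointing Z aryloxy group, giving the ketene time to decompose, and traces of acid may ionise the tertiary allylic methoxy group before the thermolysis.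
Fallback: ring G is taken from the aromatic pool; the fallback sets out from phenol 1 and bromoaldehyde 23 and comes back to the route at phenol 16. Ullmann coupling of 1 with 23 (CuI, picolinic acid, K3PO4, DMSO, 100 °C) should give the dialdehyde 6-(5-formyl-2,3-dimethoxyphenoxy)-2,3,4-trimethoxybenzaldehyde F1. One equivalent of mCPBA at −10 °C should oxidise only the ring G aldehyde, the one flanked by two oxygen substituents and para to a third, to the mono-formate F2, and methanolysis should give 3-(2-hydroxy-3,4,5-trimethoxyphenoxy)-4,5-dimethoxybenzaldehyde F3. Arylation of F3 with 14 under the conditions of step 7 should give the F–G–H aldehyde F4, and a second Dakin oxidation through the formate F5 should give 16 with the ring F hydroxyl free.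

Step 17 (fluoride displacement to the tetra-ortho-substituted D–O–E ether). Addition of the crowded 2,6-dimethoxyphenoxide to a fluoroarene that is deactivated by its para methoxy group and flanked by bromine and formyl may be so slow that base-induced degradation or air oxidation of the aldehyde and of the phenoxide takes over.
Fallback: the activating group is changed to a nitrile; the fallback sets out from aldehyde 33 and comes back at aldehyde 34. One-flask conversion of 33 (NH2OH·HCl, HCO2Na, HCO2H, reflux) through the oxime F6 should give 3-bromo-2-fluoro-5,6-dimethoxybenzonitrile F7. The nitrile is a stronger activator, slimmer than formyl and inert to base, so phenol 29 can be forced on (Cs2CO3, DMSO, 130 °C) to the A–E bromo nitrile F8. Reduction with i-Bu2AlH (toluene, −78 °C) to the N-aluminio imine F9 and hydrolysis with aq. HCl should release 34.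

Step 20 (fragment union). Oxidative addition of the electron-rich, ortho-aryloxy bromide to monovalent copper may be slow at the temperature that two large polyether fragments tolerate, with hydrodebromination of 37 and oxidative loss of phenol 16 as competing processes.
Fallback: the polarity at copper is changed from a halide coupling to an oxidative boronic acid coupling; the fallback sets out from bromide 37 and comes back at 38. Bromine–lithium exchange (n-BuLi, THF, −78 °C) to the aryllithium F10, addition of B(OMe)3 to the lithium aryltrimethoxyborate F11 and aq. HCl should give the A–E boronic acid F12. Chan–Lam coupling of F12 with 16 (Cu(OAc)2, pyridine, 4 Å molecular sieves, air, CH2Cl2, rt), which runs on divalent copper at room temperature, should give 38.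

**Further compounds**
F1 | step 6 | 6-(5-formyl-2,3-dimethoxyphenoxy)-2,3,4-trimethoxybenzaldehyde | COc1cc(C=O)cc(Oc2cc(OC)c(OC)c(OC)c2C=O)c1OC
F2 | step 6 | 2-(5-formyl-2,3-dimethoxyphenoxy)-4,5,6-trimethoxyphenyl formate | COc1cc(C=O)cc(Oc2cc(OC)c(OC)c(OC)c2OC=O)c1OC
F3 | step 6 | 3-(2-hydroxy-3,4,5-trimethoxyphenoxy)-4,5-dimethoxybenzaldehyde | COc1cc(C=O)cc(Oc2cc(OC)c(OC)c(OC)c2O)c1OC
F4 | step 6 | 3,4-dimethoxy-5-[3,4,5-trimethoxy-2-(3,4,5-trimethoxyphenoxy)phenoxy]benzaldehyde | COc1cc(Oc2c(OC)c(OC)c(OC)cc2Oc2cc(C=O)cc(OC)c2OC)cc(OC)c1OC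
F5 | step 6 | 3,4-dimethoxy-5-[3,4,5-trimethoxy-2-(3,4,5-trimethoxyphenoxy)phenoxy]phenyl formate | COc1cc(Oc2c(OC)c(OC)c(OC)cc2Oc2cc(OC=O)cc(OC)c2OC)cc(OC)c1OC
F6 | step 17 | (E)-3-bromo-2-fluoro-5,6-dimethoxybenzaldehyde oxime | COc1cc(Br)c(F)c(/C=N/O)c1OC
F7 | step 17 | 3-bromo-2-fluoro-5,6-dimethoxybenzonitrile | COc1cc(Br)c(F)c(C#N)c1OC
F8 | step 17 | A–E bromo nitrile | COc1cc(OC)c(Oc2cc(OC)c(Oc3cc(OC)c(OC)c(OC)c3Oc3cc(OC)c(Oc4c(Br)cc(OC)c(OC)c4C#N)c(OC)c3)c(OC)c2)c(OC)c1
F9 | step 17 | A–E bromo N-(diisobutylaluminio)aldimine | COc1cc(OC)c(Oc2cc(OC)c(Oc3cc(OC)c(OC)c(OC)c3Oc3cc(OC)c(Oc4c(Br)cc(OC)c(OC)c4C=N[Al](CC(C)C)CC(C)C)c(OC)c3)c(OC)c2)c(OC)c1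
F10 | step 20 | A–E aryllithium | COc1cc(OC)c(Oc2cc(OC)c(Oc3cc(OC)c(OC)c(OC)c3Oc3cc(OC)c(Oc4c([Li])cc(OC)c(OC)c4OC)c(OC)c3)c(OC)c2)c(OC)c1
F11 | step 20 | lithium A–E aryltrimethoxyborate | [Li+].COc1cc(OC)c(Oc2cc(OC)c(Oc3cc(OC)c(OC)c(OC)c3Oc3cc(OC)c(Oc4c([B-](OC)(OC)OC)cc(OC)c(OC)c4OC)c(OC)c3)c(OC)c2)c(OC)c1
F12 | step 20 | A–E arylboronic acid | COc1cc(OC)c(Oc2cc(OC)c(Oc3cc(OC)c(OC)c(OC)c3Oc3cc(OC)c(Oc4c(B(O)O)cc(OC)c(OC)c4OC)c(OC)c3)c(OC)c2)c(OC)c1
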